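**Retrosynthetic overview**
1. Late disconnections: the C8 ester (acid 31), the C11 methyl group (lactone enolate methylation) and the γ-lactone (oxidative lactonization of a C6/C12 diol that comes from a C7 vinyl group) lead back to cyclodecadiene 21.
2. C14 is then removed to give enol triflate 20 (Negishi methylation forward), and the ten-membered ring is opened across C2–C3 by a retro-[3,3] shift to cyclohexanol 17; forward this is an anionic oxy-Cope ring expansion with O-triflation in the same flask.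
3. Enabling feature: in the ten-membered carbocycle (C1–C10) the bond C2–C3 lies between the ring double bonds C1=C10 and C4=C5, so the ring is a cyclodeca-1,5-diene, the Cope isomer of a cyclohexane (C5–C10) with vinyl on C10 and the 2-propenyl unit on C5; the methyl-bearing C10 is where the activating oxygen sits.
4. Cyclohexanol 17 comes from (S)-4-silyloxycyclohexenone 1: cuprate vinyl addition (C7), Rubottom oxidation (C6–O), alkylative carbonyl transposition from C5 to C10 (enol triflate, Negishi coupling, epoxidation, formate hydrogenolysis, oxidation), then vinyl addition.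
5. Ring order: six-membered carbocycle (bought with 1), ten-membered ring (step 10), γ-lactone (step 14).

Key step: step 10

Remark: locants C1–C15 in the text are those of the target's germacranolide skeleton (C12 lactone carbonyl, C13 methyl on C11, C14 methyl on C10, C15 hydroxymethyl carbon); enantiopure enone 1 is taken as a catalogue compound.

Step 1
Reactants: 1 (S)-4-(tert-butyldimethylsilyloxy)cyclohex-2-en-1-one; 2 vinylmagnesium bromide
Product: 4 (3S,4S)-4-(tert-butyldimethylsilyloxy)-3-ethenyl-1-(triethylsilyloxy)cyclohex-1-ene, via magnesium enolate 3 (not isolated)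
Conditions: CuBr·SMe2 (10 mol %), THF, −78 °C; then Et3SiCl, Et3N, DMPU, −78 → 0 °C
Reagents that add atoms: chlorotriethylsilane, CC[Si](Cl)(CC)CC
Why: Copper-catalysed conjugate addition of the Grignard reagent should deliver the vinyl group to C7 on the face opposite to the adjacent C8 silyloxy group (trans product), and O-silylation of the regiodefined enolate fixes the C5=C6 enol ether.

Step 2
Reactants: 4 (3S,4S)-4-(tert-butyldimethylsilyloxy)-3-ethenyl-1-(triethylsilyloxy)cyclohex-1-ene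
Product: 5 (2S,3R,4S)-4-(tert-butyldimethylsilyloxy)-3-ethenyl-2-(triethylsilyloxy)cyclohexan-1-one
Conditions: mCPBA, NaHCO3, CH2Cl2, −20 → 0 °C
Reagents that add atoms: 3-chloroperoxybenzoic acid, OOC(=O)c1cccc(Cl)c1
Why: In this Rubottom oxidation the peracid should epoxidize the electron-rich enol ether anti to the C7 vinyl group and the silyloxy-oxirane should open with 1,4-shift of the triethylsilyl group, so that C6 receives its oxygen trans to C7 and already protected.

Step 3
Reactants: 5 (2S,3R,4S)-4-(tert-butyldimethylsilyloxy)-3-ethenyl-2-(triethylsilyloxy)cyclohexan-1-one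
Product: 7 (4S,5R,6S)-4-(tert-butyldimethylsilyloxy)-5-ethenyl-6-(triethylsilyloxy)cyclohex-1-en-1-yl trifluoromethanesulfonate, via potassium enolate 6 (not isolated)
Conditions: KN(SiMe3)2, THF, −78 °C; then PhNTf2, −78 → 0 °C
Reagents that add atoms: N-phenylbis(trifluoromethanesulfonimide), O=S(=O)(N(c1ccccc1)S(=O)(=O)C(F)(F)F)C(F)(F)F
Why: Kinetic deprotonation should occur at the unhindered C10 methylene and not at the silyloxy-bearing C6, and O-sulfonylation of the enolate by the triflimide gives the C5=C10 enol triflate without touching a stereocentre.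

Step 4
Reactants: 8 2-bromoprop-2-en-1-ol; 9 4-methoxybenzyl chloride
Product: 10 1-{[(2-bromoprop-2-en-1-yl)oxy]methyl}-4-methoxybenzene
Conditions: NaH, Bu4NI (cat.), THF, 0 °C → rt
Reagents that add atoms: none
Why: Williamson ether synthesis between a primary alkoxide and a reactive benzylic chloride.

Step 5
Reactants: 10 1-{[(2-bromoprop-2-en-1-yl)oxy]methyl}-4-methoxybenzene; 7 (4S,5R,6S)-4-(tert-butyldimethylsilyloxy)-5-ethenyl-6-(triethylsilyloxy)cyclohex-1-en-1-yl trifluoromethanesulfonate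
Product: 13 (4S,5R,6S)-4-(tert-butyldimethylsilyloxy)-5-ethenyl-1-{3-[(4-methoxybenzyl)oxy]prop-1-en-2-yl}-6-(triethylsilyloxy)cyclohex-1-ene, via alkenyllithium 11 (not isolated), via alkenylzinc bromide 12 (not isolated)
Conditions: 10, t-BuLi (2 equiv), Et2O, −78 °C; ZnBr2, THF, −78 → 0 °C; then 7, Pd(PPh3)4 (5 mol %), THF, rt
Reagents that add atoms: none
Why: Bromine–lithium exchange, transmetalation to zinc and Negishi coupling with the enol triflate should join C4 to C5 under conditions that leave the silyl ethers and the existing stereocentres untouched.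

Step 6
Reactants: 13 (4S,5R,6S)-4-(tert-butyldimethylsilyloxy)-5-ethenyl-1-{3-[(4-methoxybenzyl)oxy]prop-1-en-2-yl}-6-(triethylsilyloxy)cyclohex-1-ene
Product: 14 (1S,2S,3R,4S,6S)-4-(tert-butyldimethylsilyloxy)-3-ethenyl-1-{3-[(4-methoxybenzyl)oxy]prop-1-en-2-yl}-2-(triethylsilyloxy)-7-oxabicyclo[4.1.0]heptane
Conditions: mCPBA, NaHCO3, CH2Cl2, −20 → 0 °C
Reagents that add atoms: 3-chloroperoxybenzoic acid, OOC(=O)c1cccc(Cl)c1
Why: Prilezhaev epoxidation should select the trisubstituted ring double bond C5=C10, the most electron-rich of the three alkenes, and approach anti to the allylic C6 silyloxy group, which sets C5 and C10 with the oxirane oxygen on the face opposite to the C6 oxygen.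

Step 7
Reactants: 14 (1S,2S,3R,4S,6S)-4-(tert-butyldimethylsilyloxy)-3-ethenyl-1-{3-[(4-methoxybenzyl)oxy]prop-1-en-2-yl}-2-(triethylsilyloxy)-7-oxabicyclo[4.1.0]heptane
Product: 15 (1S,2S,3S,4R,5S)-5-(tert-butyldimethylsilyloxy)-4-ethenyl-2-{3-[(4-methoxybenzyl)oxy]prop-1-en-2-yl}-3-(triethylsilyloxy)cyclohexan-1-ol
Conditions: Pd2(dba)3 (2.5 mol %), PBu3 (10 mol %), HCO2H, Et3N, THF, rt
Reagents that add atoms: none
Why: In this formate hydrogenolysis of a vinyl epoxide, zerovalent palladium should ionize the allylic C5–O bond with inversion and the metal-bound formate should pass hydride to the more substituted allyl terminus C5 from the metal side, so that H5 ends up on the face of the C6 oxygen (2-propenyl group trans to it and equatorial), the 1,1-disubstituted alkene stays terminal and C10 keeps a secondary hydroxyl.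

Step 8
Reactants: 15 (1S,2S,3S,4R,5S)-5-(tert-butyldimethylsilyloxy)-4-ethenyl-2-{3-[(4-methoxybenzyl)oxy]prop-1-en-2-yl}-3-(triethylsilyloxy)cyclohexan-1-ol
Product: 16 (2R,3S,4R,5S)-5-(tert-butyldimethylsilyloxy)-4-ethenyl-2-{3-[(4-methoxybenzyl)oxy]prop-1-en-2-yl}-3-(triethylsilyloxy)cyclohexan-1-one
Conditions: Dess–Martin periodinane, NaHCO3, CH2Cl2, 0 °C
Reagents that add atoms: none
Why: Dess–Martin oxidation under buffered, non-basic conditions should give the C10 ketone without epimerizing C5 or eliminating the β-silyloxy groups, which completes the transposition of the carbonyl group from C5 to C10.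

Step 9
Reactants: 16 (2R,3S,4R,5S)-5-(tert-butyldimethylsilyloxy)-4-ethenyl-2-{3-[(4-methoxybenzyl)oxy]prop-1-en-2-yl}-3-(triethylsilyloxy)cyclohexan-1-one; 2 vinylmagnesium bromide
Product: 17 (1R,2R,3S,4R,5S)-5-(tert-butyldimethylsilyloxy)-1,4-diethenyl-2-{3-[(4-methoxybenzyl)oxy]prop-1-en-2-yl}-3-(triethylsilyloxy)cyclohexan-1-ol
Conditions: CeCl3 (anhydrous), THF, −78 °C
Reagents that add atoms: none
Why: The organocerium reagent formed from the Grignard reagent and CeCl3 adds to the carbonyl group faster than it enolizes the ketone, and on the chair with all four substituents equatorial it should attack from the equatorial side, as vinyl additions to 2-substituted cyclohexanones do, which sets C10 with the vinyl group equatorial and trans to the C5 alkenyl group and the hydroxyl axial.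

Step 10
Reactants: 17 (1R,2R,3S,4R,5S)-5-(tert-butyldimethylsilyloxy)-1,4-diethenyl-2-{3-[(4-methoxybenzyl)oxy]prop-1-en-2-yl}-3-(triethylsilyloxy)cyclohexan-1-ol
Product: 20 (1Z,5Z,7R,8R,9S)-9-(tert-butyldimethylsilyloxy)-8-ethenyl-5-{[(4-methoxybenzyl)oxy]methyl}-7-(triethylsilyloxy)cyclodeca-1,5-dien-1-yl trifluoromethanesulfonate, via potassium alkoxide 18 (not isolated), via potassium enolate 19 (not isolated)
Conditions: KH, 18-crown-6, THF, 0 → 25 °C; then N-(5-chloropyridin-2-yl)bis(trifluoromethanesulfonimide), −78 → 0 °C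
Reagents that add atoms: N-(5-chloropyridin-2-yl)bis(trifluoromethanesulfonimide), O=S(=O)(N(c1ccc(Cl)cn1)S(=O)(=O)C(F)(F)F)C(F)(F)F
Why: KH with 18-crown-6 turns the tertiary alcohol into the crown-separated potassium alkoxide 18, whose oxygen lone pairs weaken the C5–C10 bond so that the [3,3]-sigmatropic shift (anionic oxy-Cope rearrangement) should run near room temperature, forming C2–C3 while C5–C10 breaks. The closest known reaction type is the anionic oxy-Cope ring expansion of trans-1,2-divinylcyclohexan-1-ols to (E)-cyclodec-5-enones with O-sulfonylation of the enolate so formed. The ten-membered ring is closed by ring expansion (six ring atoms plus the four alkene carbons) through a chair-like six-centre transition state, suprafacial on both allyl halves, in which the vinyl group on C10 and the 2-propenyl unit on C5 are both equatorial on the chair cyclohexane. No new stereocentre arises: C5 and C10 become trigonal, C6, C7 and C8 are untouched, and the chair transition state fixes both new ring double bonds as trans within the ring (C9 anti to C2, C6 anti to C3), the descriptors being Z only because of the oxygen substituents. The step needs the trans-diequatorial 1,2-dialkenyl arrangement, secured by the equatorial C5 substituent and the equatorial vinyl delivery of step 9, and an alkoxide free of side channels, secured because both silyl ethers are trans-1,3 to the axial C10 oxygen (no silyl migration) and no leaving group is β to the enolate carbon. The rearrangement is irreversible because it ends in the regiodefined enolate 19 (C1=C10–O), which is captured as the triflate at −78 °C before proton exchange can scramble it.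

Step 11
Reactants: 20 (1Z,5Z,7R,8R,9S)-9-(tert-butyldimethylsilyloxy)-8-ethenyl-5-{[(4-methoxybenzyl)oxy]methyl}-7-(triethylsilyloxy)cyclodeca-1,5-dien-1-yl trifluoromethanesulfonate
Product: 21 (1E,5Z,7R,8R,9S)-9-(tert-butyldimethylsilyloxy)-8-ethenyl-5-{[(4-methoxybenzyl)oxy]methyl}-1-methyl-7-(triethylsilyloxy)cyclodeca-1,5-diene
Conditions: Me2Zn, Pd(PPh3)4 (5 mol %), THF, 25 °C
Reagents that add atoms: dimethylzinc, C[Zn]C
Why: Negishi coupling of the enol triflate proceeds with retention of double-bond geometry and installs C14, so that C1=C10 becomes the E-trisubstituted alkene of the target at a temperature too low for thermal Cope reversion.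

Step 12
Reactants: 21 (1E,5Z,7R,8R,9S)-9-(tert-butyldimethylsilyloxy)-8-ethenyl-5-{[(4-methoxybenzyl)oxy]methyl}-1-methyl-7-(triethylsilyloxy)cyclodeca-1,5-diene
Product: 23 2-[(1R,2R,3Z,7E,10S)-10-(tert-butyldimethylsilyloxy)-4-{[(4-methoxybenzyl)oxy]methyl}-8-methyl-2-(triethylsilyloxy)cyclodeca-3,7-dien-1-yl]ethan-1-ol, via alkylborane 22 (not isolated)
Conditions: 9-BBN, THF, 0 °C → rt; then aq. NaOH, H2O2, 0 °C
Reagents that add atoms: hydrogen peroxide, OO
Why: Hydroboration with the bulky dialkylborane is anti-Markovnikov and should select the monosubstituted C7 vinyl group over the two trisubstituted ring alkenes, and oxidation of the C–B bond gives the primary alcohol at C12.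

Step 13
Reactants: 23 2-[(1R,2R,3Z,7E,10S)-10-(tert-butyldimethylsilyloxy)-4-{[(4-methoxybenzyl)oxy]methyl}-8-methyl-2-(triethylsilyloxy)cyclodeca-3,7-dien-1-yl]ethan-1-ol
Product: 24 2-[(1S,2R,3Z,7E,10S)-10-(tert-butyldimethylsilyloxy)-2-hydroxy-4-{[(4-methoxybenzyl)oxy]methyl}-8-methylcyclodeca-3,7-dien-1-yl]ethan-1-ol
Conditions: PPTS (20 mol %), MeOH/CH2Cl2, 0 °C
Reagents that add atoms: none
Why: Acid-catalysed methanolysis cleaves the secondary triethylsilyl ether much faster than the tert-butyldimethylsilyl ether at C8, and the mild pyridinium acid should spare the 4-methoxybenzyl ether and the 1,5-diene.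

Step 14
Reactants: 24 2-[(1S,2R,3Z,7E,10S)-10-(tert-butyldimethylsilyloxy)-2-hydroxy-4-{[(4-methoxybenzyl)oxy]methyl}-8-methylcyclodeca-3,7-dien-1-yl]ethan-1-ol
Product: 26 (3aS,4S,6E,10Z,11aR)-4-(tert-butyldimethylsilyloxy)-10-{[(4-methoxybenzyl)oxy]methyl}-6-methyl-3a,4,5,8,9,11a-hexahydrocyclodeca[b]furan-2(3H)-one, via lactol 25 (not isolated)
Conditions: TEMPO (20 mol %), PhI(OAc)2 (2.5 equiv), CH2Cl2, rt
Reagents that add atoms: none
Why: The oxoammonium catalyst oxidizes the primary alcohol selectively, the aldehyde is trapped by the C6 hydroxyl as a five-membered lactol and this is oxidized on to the trans-fused γ-lactone, while the protected C8 oxygen cannot compete for the acyl carbon.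

Step 15
Reactants: 26 (3aS,4S,6E,10Z,11aR)-4-(tert-butyldimethylsilyloxy)-10-{[(4-methoxybenzyl)oxy]methyl}-6-methyl-3a,4,5,8,9,11a-hexahydrocyclodeca[b]furan-2(3H)-one
Product: 28 (3S,3aS,4S,6E,10Z,11aR)-4-(tert-butyldimethylsilyloxy)-10-{[(4-methoxybenzyl)oxy]methyl}-3,6-dimethyl-3a,4,5,8,9,11a-hexahydrocyclodeca[b]furan-2(3H)-one, via lithium enolate 27 (not isolated)
Conditions: LiN(iPr)2, THF, −78 °C; then MeI, −78 → −40 °C
Reagents that add atoms: iodomethane, CI
Why: Alkylation of the lactone enolate should occur on the face that carries only H7, anti to the C7–C8 bond of the trans-fused bicycle, which sets C11 with the methyl group cis to H7 (11S), also the thermodynamically preferred epimer.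

Step 16
Reactants: 28 (3S,3aS,4S,6E,10Z,11aR)-4-(tert-butyldimethylsilyloxy)-10-{[(4-methoxybenzyl)oxy]methyl}-3,6-dimethyl-3a,4,5,8,9,11a-hexahydrocyclodeca[b]furan-2(3H)-one
Product: 29 (3S,3aR,4S,6E,10Z,11aR)-4-hydroxy-10-{[(4-methoxybenzyl)oxy]methyl}-3,6-dimethyl-3a,4,5,8,9,11a-hexahydrocyclodeca[b]furan-2(3H)-one
Conditions: HF·pyridine, pyridine, THF, 0 °C → rt
Reagents that add atoms: none
Why: Buffered fluoride under slightly acidic conditions removes the secondary silyl ether without generating a free C8 alkoxide, which avoids translactonization to the 8,12-lactone and leaves the 4-methoxybenzyl ether in place.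

Step 17
Reactants: 30 2-(bromomethyl)prop-2-enoic acid
Product: 31 2-(acetoxymethyl)prop-2-enoic acid
Conditions: KOAc (2.2 equiv), DMF, rt; then aq. HCl
Reagents that add atoms: potassium acetate, CC(=O)[O-].[K+]
Why: Nucleophilic substitution of the reactive allylic bromide by acetate on the carboxylate salt, where direct attack and attack with allylic transposition give the same product.

Step 18
Reactants: 29 (3S,3aR,4S,6E,10Z,11aR)-4-hydroxy-10-{[(4-methoxybenzyl)oxy]methyl}-3,6-dimethyl-3a,4,5,8,9,11a-hexahydrocyclodeca[b]furan-2(3H)-one; 31 2-(acetoxymethyl)prop-2-enoic acid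
Product: 32 (3S,3aR,4S,6E,10Z,11aR)-10-{[(4-methoxybenzyl)oxy]methyl}-3,6-dimethyl-2-oxo-2,3,3a,4,5,8,9,11a-octahydrocyclodeca[b]furan-4-yl 2-(acetoxymethyl)prop-2-enoate
Conditions: EDC·HCl, DMAP (10 mol %), CH2Cl2, 0 °C → rt
Reagents that add atoms: none
Why: Steglich esterification should acylate the only free hydroxyl group (C8) with retention at C8 under nearly neutral conditions that the acrylate and the lactone tolerate.

Step 19
Reactants: 32 (3S,3aR,4S,6E,10Z,11aR)-10-{[(4-methoxybenzyl)oxy]methyl}-3,6-dimethyl-2-oxo-2,3,3a,4,5,8,9,11a-octahydrocyclodeca[b]furan-4-yl 2-(acetoxymethyl)prop-2-enoate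
Product: 33 (3S,3aR,4S,6E,10Z,11aR)-10-(hydroxymethyl)-3,6-dimethyl-2-oxo-2,3,3a,4,5,8,9,11a-octahydrocyclodeca[b]furan-4-yl 2-(acetoxymethyl)prop-2-enoate (CNP0291063.1)
Conditions: DDQ, CH2Cl2/pH 7 buffer, 0 °C
Reagents that add atoms: none
Why: Oxidative cleavage of the 4-methoxybenzyl ether (hydride abstraction, then hydrolysis of the oxocarbenium ion) should free the C15 hydroxyl under neutral conditions that leave both esters, the lactone and the diene untouched.

**Compound list**
1 | (S)-4-(tert-butyldimethylsilyloxy)cyclohex-2-en-1-one | O=C1C=C[C@@H](O[Si](C)(C)C(C)(C)C)CC1 | starting material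
2 | vinylmagnesium bromide | C=C[Mg]Br | starting material
3 | magnesium enolate: bromomagnesium (3S,4S)-4-(tert-butyldimethylsilyloxy)-3-ethenylcyclohex-1-en-1-olate | Br[Mg]OC1=C[C@H](C=C)[C@@H](O[Si](C)(C)C(C)(C)C)CC1 | intermediate
4 | (3S,4S)-4-(tert-butyldimethylsilyloxy)-3-ethenyl-1-(triethylsilyloxy)cyclohex-1-ene | CC[Si](CC)(CC)OC1=C[C@H](C=C)[C@@H](O[Si](C)(C)C(C)(C)C)CC1 | intermediate
5 | (2S,3R,4S)-4-(tert-butyldimethylsilyloxy)-3-ethenyl-2-(triethylsilyloxy)cyclohexan-1-one | O=C1[C@@H](O[Si](CC)(CC)CC)[C@H](C=C)[C@@H](O[Si](C)(C)C(C)(C)C)CC1 | intermediate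
6 | potassium enolate: potassium (4S,5R,6S)-4-(tert-butyldimethylsilyloxy)-5-ethenyl-6-(triethylsilyloxy)cyclohex-1-en-1-olate | [K]OC1=CC[C@H](O[Si](C)(C)C(C)(C)C)[C@@H](C=C)[C@@H]1O[Si](CC)(CC)CC | intermediate
7 | (4S,5R,6S)-4-(tert-butyldimethylsilyloxy)-5-ethenyl-6-(triethylsilyloxy)cyclohex-1-en-1-yl trifluoromethanesulfonate | O=S(=O)(OC1=CC[C@H](O[Si](C)(C)C(C)(C)C)[C@@H](C=C)[C@@H]1O[Si](CC)(CC)CC)C(F)(F)F | intermediate
8 | 2-bromoprop-2-en-1-ol | OCC(Br)=C | starting material
9 | 4-methoxybenzyl chloride | COc1ccc(CCl)cc1 | starting material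
10 | 1-{[(2-bromoprop-2-en-1-yl)oxy]methyl}-4-methoxybenzene | C=C(Br)COCc1ccc(OC)cc1 | intermediate
11 | alkenyllithium: {3-[(4-methoxybenzyl)oxy]prop-1-en-2-yl}lithium | [Li]C(=C)COCc1ccc(OC)cc1 | intermediate
12 | alkenylzinc bromide: bromo{3-[(4-methoxybenzyl)oxy]prop-1-en-2-yl}zinc | Br[Zn]C(=C)COCc1ccc(OC)cc1 | intermediate
13 | (4S,5R,6S)-4-(tert-butyldimethylsilyloxy)-5-ethenyl-1-{3-[(4-methoxybenzyl)oxy]prop-1-en-2-yl}-6-(triethylsilyloxy)cyclohex-1-ene | C=C(COCc1ccc(OC)cc1)C1=CC[C@H](O[Si](C)(C)C(C)(C)C)[C@@H](C=C)[C@@H]1O[Si](CC)(CC)CC | intermediate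
14 | (1S,2S,3R,4S,6S)-4-(tert-butyldimethylsilyloxy)-3-ethenyl-1-{3-[(4-methoxybenzyl)oxy]prop-1-en-2-yl}-2-(triethylsilyloxy)-7-oxabicyclo[4.1.0]heptane | C=C(COCc1ccc(OC)cc1)[C@]12O[C@H]1C[C@H](O[Si](C)(C)C(C)(C)C)[C@@H](C=C)[C@@H]2O[Si](CC)(CC)CC | intermediate
15 | (1S,2S,3S,4R,5S)-5-(tert-butyldimethylsilyloxy)-4-ethenyl-2-{3-[(4-methoxybenzyl)oxy]prop-1-en-2-yl}-3-(triethylsilyloxy)cyclohexan-1-ol | C=C(COCc1ccc(OC)cc1)[C@H]1[C@@H](O)C[C@H](O[Si](C)(C)C(C)(C)C)[C@@H](C=C)[C@@H]1O[Si](CC)(CC)CC | intermediate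
16 | (2R,3S,4R,5S)-5-(tert-butyldimethylsilyloxy)-4-ethenyl-2-{3-[(4-methoxybenzyl)oxy]prop-1-en-2-yl}-3-(triethylsilyloxy)cyclohexan-1-one | C=C(COCc1ccc(OC)cc1)[C@H]1C(=O)C[C@H](O[Si](C)(C)C(C)(C)C)[C@@H](C=C)[C@@H]1O[Si](CC)(CC)CC | intermediate
17 | (1R,2R,3S,4R,5S)-5-(tert-butyldimethylsilyloxy)-1,4-diethenyl-2-{3-[(4-methoxybenzyl)oxy]prop-1-en-2-yl}-3-(triethylsilyloxy)cyclohexan-1-ol | C=C(COCc1ccc(OC)cc1)[C@H]1[C@](O)(C=C)C[C@H](O[Si](C)(C)C(C)(C)C)[C@@H](C=C)[C@@H]1O[Si](CC)(CC)CC | intermediate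
18 | potassium alkoxide: potassium (1R,2R,3S,4R,5S)-5-(tert-butyldimethylsilyloxy)-1,4-diethenyl-2-{3-[(4-methoxybenzyl)oxy]prop-1-en-2-yl}-3-(triethylsilyloxy)cyclohexan-1-olate | C=C(COCc1ccc(OC)cc1)[C@H]1[C@](O[K])(C=C)C[C@H](O[Si](C)(C)C(C)(C)C)[C@@H](C=C)[C@@H]1O[Si](CC)(CC)CC | intermediate
19 | potassium enolate: potassium (1Z,5Z,7R,8R,9S)-9-(tert-butyldimethylsilyloxy)-8-ethenyl-5-{[(4-methoxybenzyl)oxy]methyl}-7-(triethylsilyloxy)cyclodeca-1,5-dien-1-olate | CC(C)(C)[Si](C)(C)O[C@H]1C/C(O[K])=C/CC/C(COCc2ccc(OC)cc2)=C/[C@@H](O[Si](CC)(CC)CC)[C@@H]1C=C | intermediate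
20 | (1Z,5Z,7R,8R,9S)-9-(tert-butyldimethylsilyloxy)-8-ethenyl-5-{[(4-methoxybenzyl)oxy]methyl}-7-(triethylsilyloxy)cyclodeca-1,5-dien-1-yl trifluoromethanesulfonate | CC(C)(C)[Si](C)(C)O[C@H]1C/C(OS(=O)(=O)C(F)(F)F)=C/CC/C(COCc2ccc(OC)cc2)=C/[C@@H](O[Si](CC)(CC)CC)[C@@H]1C=C | intermediate
21 | (1E,5Z,7R,8R,9S)-9-(tert-butyldimethylsilyloxy)-8-ethenyl-5-{[(4-methoxybenzyl)oxy]methyl}-1-methyl-7-(triethylsilyloxy)cyclodeca-1,5-diene | CC(C)(C)[Si](C)(C)O[C@H]1C/C(C)=C/CC/C(COCc2ccc(OC)cc2)=C/[C@@H](O[Si](CC)(CC)CC)[C@@H]1C=C | intermediate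
22 | alkylborane: 9-{2-[(1R,2R,3Z,7E,10S)-10-(tert-butyldimethylsilyloxy)-4-{[(4-methoxybenzyl)oxy]methyl}-8-methyl-2-(triethylsilyloxy)cyclodeca-3,7-dien-1-yl]ethyl}-9-borabicyclo[3.3.1]nonane | CC(C)(C)[Si](C)(C)O[C@H]1C/C(C)=C/CC/C(COCc2ccc(OC)cc2)=C/[C@@H](O[Si](CC)(CC)CC)[C@@H]1CCB3C4CCCC3CCC4 | intermediate
23 | 2-[(1R,2R,3Z,7E,10S)-10-(tert-butyldimethylsilyloxy)-4-{[(4-methoxybenzyl)oxy]methyl}-8-methyl-2-(triethylsilyloxy)cyclodeca-3,7-dien-1-yl]ethan-1-ol | CC(C)(C)[Si](C)(C)O[C@H]1C/C(C)=C/CC/C(COCc2ccc(OC)cc2)=C/[C@@H](O[Si](CC)(CC)CC)[C@@H]1CCO | intermediate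
24 | 2-[(1S,2R,3Z,7E,10S)-10-(tert-butyldimethylsilyloxy)-2-hydroxy-4-{[(4-methoxybenzyl)oxy]methyl}-8-methylcyclodeca-3,7-dien-1-yl]ethan-1-ol | CC(C)(C)[Si](C)(C)O[C@H]1C/C(C)=C/CC/C(COCc2ccc(OC)cc2)=C/[C@@H](O)[C@@H]1CCO | intermediate
25 | lactol: (3aS,4S,6E,10Z,11aR)-4-(tert-butyldimethylsilyloxy)-10-{[(4-methoxybenzyl)oxy]methyl}-6-methyl-2,3,3a,4,5,8,9,11a-octahydrocyclodeca[b]furan-2-ol (both epimers at C2) | CC(C)(C)[Si](C)(C)O[C@H]1C/C(C)=C/CC/C(COCc3ccc(OC)cc3)=C/[C@H]2OC(O)C[C@H]12 | intermediate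
26 | (3aS,4S,6E,10Z,11aR)-4-(tert-butyldimethylsilyloxy)-10-{[(4-methoxybenzyl)oxy]methyl}-6-methyl-3a,4,5,8,9,11a-hexahydrocyclodeca[b]furan-2(3H)-one | CC(C)(C)[Si](C)(C)O[C@H]1C/C(C)=C/CC/C(COCc3ccc(OC)cc3)=C/[C@H]2OC(=O)C[C@H]12 | intermediate
27 | lithium enolate: lithium (3aS,4S,6E,10Z,11aR)-4-(tert-butyldimethylsilyloxy)-10-{[(4-methoxybenzyl)oxy]methyl}-6-methyl-3a,4,5,8,9,11a-hexahydrocyclodeca[b]furan-2-olate | CC(C)(C)[Si](C)(C)O[C@H]1C/C(C)=C/CC/C(COCc3ccc(OC)cc3)=C/[C@H]2OC(O[Li])=C[C@H]12 | intermediate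
28 | (3S,3aS,4S,6E,10Z,11aR)-4-(tert-butyldimethylsilyloxy)-10-{[(4-methoxybenzyl)oxy]methyl}-3,6-dimethyl-3a,4,5,8,9,11a-hexahydrocyclodeca[b]furan-2(3H)-one | CC(C)(C)[Si](C)(C)O[C@H]1C/C(C)=C/CC/C(COCc3ccc(OC)cc3)=C/[C@H]2OC(=O)[C@@H](C)[C@H]12 | intermediate
29 | (3S,3aR,4S,6E,10Z,11aR)-4-hydroxy-10-{[(4-methoxybenzyl)oxy]methyl}-3,6-dimethyl-3a,4,5,8,9,11a-hexahydrocyclodeca[b]furan-2(3H)-one | O[C@H]1C/C(C)=C/CC/C(COCc3ccc(OC)cc3)=C/[C@H]2OC(=O)[C@@H](C)[C@H]12 | intermediate
30 | 2-(bromomethyl)prop-2-enoic acid | C=C(CBr)C(=O)O | starting material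
31 | 2-(acetoxymethyl)prop-2-enoic acid | C=C(COC(C)=O)C(=O)O | intermediate
32 | (3S,3aR,4S,6E,10Z,11aR)-10-{[(4-methoxybenzyl)oxy]methyl}-3,6-dimethyl-2-oxo-2,3,3a,4,5,8,9,11a-octahydrocyclodeca[b]furan-4-yl 2-(acetoxymethyl)prop-2-enoate | C=C(COC(C)=O)C(=O)O[C@H]1C/C(C)=C/CC/C(COCc3ccc(OC)cc3)=C/[C@H]2OC(=O)[C@@H](C)[C@H]12 | intermediate
33 | (3S,3aR,4S,6E,10Z,11aR)-10-(hydroxymethyl)-3,6-dimethyl-2-oxo-2,3,3a,4,5,8,9,11a-octahydrocyclodeca[b]furan-4-yl 2-(acetoxymethyl)prop-2-enoate (CNP0291063.1) | C=C(COC(C)=O)C(=O)O[C@H]1C/C(C)=C/CC/C(CO)=C/[C@H]2OC(=O)[C@@H](C)[C@H]12 | target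

**Step count and risks**
Total step count: 19. Longest linear sequence: 17 steps (steps 1–3, 5–16, 18, 19); steps 4 and 17 make the two side reagents.

The three steps most likely to fail:

Step 10. The alkoxide may cleave the C5–C10 bond heterolytically instead of rearranging in concert, which would be followed by loss of the C6 silyloxy group; or the enolate may exchange protons before it is sulfonylated, losing its regio- and geometric definition. The fallback sets out from 17 and runs the uncharged thermal oxy-Cope rearrangement (1,2-dichlorobenzene, about 190 °C, sealed tube), where the enol tautomerizes to the ten-membered ketone (5Z,7R,8R,9S)-9-(tert-butyldimethylsilyloxy)-8-ethenyl-5-{[(4-methoxybenzyl)oxy]methyl}-7-(triethylsilyloxy)cyclodec-5-en-1-one F1. This ketone is then deprotonated kinetically on the C1 side with KN(SiMe3)2 at −78 °C (the C9 side is flanked by the silyloxy-bearing C8) and sulfonylated with the same triflimide, passing through 19 and rejoining the route at 20.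

Step 9. The vinyl group may be delivered axially instead of equatorially, or the doubly activated C5–H may be enolized with β-elimination of the C6 silyloxy group. The fallback sets out from 16 and builds the carbinol under thermodynamic control. A Corey–Chaykovsky reaction with dimethylsulfoxonium methylide (Me3S(O)I, NaH, DMSO, rt) adds reversibly and should place the new C–C bond equatorial, giving the spiro-epoxide (3S,4R,5S,6R,7S)-7-(tert-butyldimethylsilyloxy)-6-ethenyl-4-{3-[(4-methoxybenzyl)oxy]prop-1-en-2-yl}-5-(triethylsilyloxy)-1-oxaspiro[2.5]octane F2. Excess dimethylsulfonium methylide (Me3SI, n-BuLi, THF, −10 °C → rt) then opens the oxirane at its CH2 group and the resulting ylide eliminates Me2S, which gives the vinyl carbinol and comes back to the route at 17.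

Step 7. Hydride may be delivered to the wrong terminus of the allylpalladium intermediate (C3 instead of C5), or β-elimination may give a triene. The fallback sets out from 14 and uses a Meinwald rearrangement with a mild Lewis acid (MgBr2·OEt2, Et2O, 0 °C): ionization at the allyl-stabilized C5 and a 1,2-hydride shift from C10 give the ketone directly, so it comes back to the route at 16 and step 8 is skipped. Compounds outside the list on this way: none F0.

**Further compounds**
F1 | step 10 | (5Z,7R,8R,9S)-9-(tert-butyldimethylsilyloxy)-8-ethenyl-5-{[(4-methoxybenzyl)oxy]methyl}-7-(triethylsilyloxy)cyclodec-5-en-1-one | CC(C)(C)[Si](C)(C)O[C@H]1CC(=O)CCC/C(COCc2ccc(OC)cc2)=C/[C@@H](O[Si](CC)(CC)CC)[C@@H]1C=C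
F2 | step 9 | (3S,4R,5S,6R,7S)-7-(tert-butyldimethylsilyloxy)-6-ethenyl-4-{3-[(4-methoxybenzyl)oxy]prop-1-en-2-yl}-5-(triethylsilyloxy)-1-oxaspiro[2.5]octane | C=C(COCc1ccc(OC)cc1)[C@H]1[C@]2(CO2)C[C@H](O[Si](C)(C)C(C)(C)C)[C@@H](C=C)[C@@H]1O[Si](CC)(CC)CC
F0 | step 7 | none | none
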